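The lactone carbonyl C2 touches only O1 and C3, so it is excised as carbon monoxide, leaving an acyclic (R)-homopropargylic alcohol: C5 carries the hydroxyl, C4 the ring B (3,4,5-trimethoxyphenyl) methylene, and C3 is the inner carbon of an alkyne capped by ring A (3,4-dimethoxyphenyl). One palladium-catalysed cyclocarbonylation forges O1-C2 and C2-C3, closes the five-membered ring and, because the hydroxyl sits on C5, fixes which benzyl arm flanks the carbonyl. C4 is set earlier by lipase desymmetrisation of a prochiral diol. C3 is set last by hydrogenation of the (E)-benzylidene lactone and base equilibration to the trans isomer.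

Key step: step 8

Numbering: lactone O1, C2 (carbonyl), C3, C4, C5. Ring A is 3,4-dimethoxyphenyl on the C3 methylene and ring B is 3,4,5-trimethoxyphenyl on the C4 methylene. The target SMILES reads as the trans (3R,4R) isomer.

Assumption: the lipase is taken to acetylate the pro-R hydroxymethyl arm of the prochiral diol, as it does for other 2-(arylmethyl)propane-1,3-diols. Sense and level of selection are to be confirmed on the monoacetate (Mosher esters or chiral HPLC) before material is advanced.

Design choices:
- **Which monoacetate is needed.** The acetylated arm becomes C5 and the free arm becomes C3, which calls for the (R)-monoacetate.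
- **Why no diazophosphonate homologation.** The derived aldehyde has an acetoxy group beta to the carbonyl and an acidic C4-H. Basic conditions (K2CO3/MeOH or KOt-Bu) would invite loss of acetic acid, methanolysis followed by retro-aldol cleavage, and racemisation.
- **What replaces it.** The alkyne is built by the near-neutral dibromoolefination. Strong base is applied only once C4 is no longer alpha to a carbonyl, and the same organolithium also removes the acetate, so no separate deprotection is needed.
- **Handling of the monoacetate.** A 1,3-acetyl shift would convert it into its enantiomer, so it is oxidised without storage.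

Step 1
Reactants: 1 diethyl malonate; 2 3,4,5-trimethoxybenzyl chloride
Product: 4 diethyl 2-(3,4,5-trimethoxybenzyl)malonate, via sodium diethyl malonate 3 (not isolated)
Conditions: 1 (1.5 equiv), NaH, THF, 0 °C; then 2, reflux
Reagents that add atoms: none
Why: Malonic ester alkylation: the preformed, stabilised enolate 3 should displace chloride from the primary benzylic carbon by SN2, the excess of 1 holding back double benzylation, and no stereocentre arises.

Step 2
Reactants: 4 diethyl 2-(3,4,5-trimethoxybenzyl)malonate
Product: 5 2-(3,4,5-trimethoxybenzyl)propane-1,3-diol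
Conditions: LiAlH4, THF, 0 °C to reflux; H2O/aq NaOH work-up
Reagents that add atoms: none
Why: Exhaustive LiAlH4 reduction of both esters should give the 2-substituted propane-1,3-diol, whose central carbon (the future C4) is prochiral because its two hydroxymethyl arms are enantiotopic, the aryl methyl ethers being inert.

Step 3
Reactants: 5 2-(3,4,5-trimethoxybenzyl)propane-1,3-diol
Product: 6 (R)-3-hydroxy-2-(3,4,5-trimethoxybenzyl)propyl acetate
Conditions: Burkholderia cepacia lipase (immobilised), vinyl acetate (3 equiv), i-Pr2O, 25 °C
Reagents that add atoms: vinyl acetate, C=COC(C)=O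
Why: Enzymatic desymmetrisation by irreversible lipase transesterification: the chiral acyl-enzyme pocket should acetylate only the pro-R hydroxymethyl arm, which sets C4 as R, tautomerisation of the released enol blocks the back reaction, and wrongly acetylated material is the faster substrate for a second acetylation and is drained to the achiral diacetate.

Step 4
Reactants: 6 (R)-3-hydroxy-2-(3,4,5-trimethoxybenzyl)propyl acetate
Product: 7 (S)-2-formyl-3-(3,4,5-trimethoxyphenyl)propyl acetate
Conditions: TEMPO (10 mol %), PhI(OAc)2, CH2Cl2, 0 °C to rt; used crude at once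
Reagents that add atoms: none
Why: Oxoammonium (TEMPO/PhI(OAc)2) oxidation stops at the aldehyde and runs without base, so neither enolisation at C4 nor beta-elimination of the acetoxy group should intervene, and the descriptor reads S only because CHO outranks CH2OAc.

Step 5
Reactants: 7 (S)-2-formyl-3-(3,4,5-trimethoxyphenyl)propyl acetate
Product: 8 (R)-4,4-dibromo-2-(3,4,5-trimethoxybenzyl)but-3-en-1-yl acetate
Conditions: CBr4 (2 equiv), PPh3 (4 equiv), CH2Cl2, 0 °C; then 7, -20 to 0 °C
Reagents that add atoms: carbon tetrabromide, BrC(Br)(Br)Br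
Why: Ramirez olefination (first stage of the Corey-Fuchs sequence): the weakly basic ylide Ph3P=CBr2 should add to the aldehyde in Wittig fashion faster than it deprotonates C4, the acetate survives, and in 8 the C4-H is merely allylic and no longer epimerisable.

Step 6
Reactants: 8 (R)-4,4-dibromo-2-(3,4,5-trimethoxybenzyl)but-3-en-1-yl acetate
Product: 10 (R)-2-(3,4,5-trimethoxybenzyl)but-3-yn-1-ol, via dilithiated alkynol 9 (not isolated)
Conditions: n-BuLi (4.5 equiv), THF, -78 °C; then H2O
Reagents that add atoms: none
Why: Second stage of the Corey-Fuchs sequence: bromine-lithium exchange, Fritsch-Buttenberg-Wiechell 1,2-hydrogen shift of the carbenoid and deprotonation give the acetylide, while two further equivalents of n-BuLi add to the acetate carbonyl and release the C5 alkoxide, so alkyne formation and deprotection should occur in one flask without touching C4 at -78 °C.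

Step 7
Reactants: 10 (R)-2-(3,4,5-trimethoxybenzyl)but-3-yn-1-ol; 11 4-iodo-1,2-dimethoxybenzene
Product: 12 (R)-4-(3,4-dimethoxyphenyl)-2-(3,4,5-trimethoxybenzyl)but-3-yn-1-ol
Conditions: PdCl2(PPh3)2 (2 mol %), CuI (4 mol %), Et3N, THF, rt, degassed
Reagents that add atoms: none
Why: Sonogashira coupling: oxidative addition of the aryl iodide to zerovalent palladium, transmetalation from the copper acetylide and reductive elimination should form the sp-sp2 bond at room temperature, the free primary alcohol being tolerated and the mild amine base leaving the propargylic C4-H alone.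

Step 8
Reactants: 12 (R)-4-(3,4-dimethoxyphenyl)-2-(3,4,5-trimethoxybenzyl)but-3-yn-1-ol; 13 carbon monoxide
Product: 14 (R,E)-3-(3,4-dimethoxybenzylidene)-4-(3,4,5-trimethoxybenzyl)dihydrofuran-2(3H)-one
Conditions: PdCl2(PPh3)2 (5 mol %), SnCl2 (anhydrous, 5 mol %), CO (7 bar), MeCN, 75 °C
Reagents that add atoms: carbon monoxide (13), [C-]#[O+]
Why: Divalent palladium, made labile by the SnCl3 ligand that SnCl2 generates, binds CO and is attacked by the C5 hydroxyl to give the alkoxycarbonyl complex ROC(O)PdCl(PPh3)2 with release of HCl; the tethered alkyne then inserts syn into the Pd-acyl bond and HCl cleaves the vinyl-Pd bond with retention, so divalent palladium returns without any redox change. The closest known reaction type is the palladium/tin-catalysed cyclocarbonylation of but-3-yn-1-ols to alpha-methylene- and alpha-alkylidene-gamma-butyrolactones. The lactone closes in the 5-exo-dig mode, C2 bonding to C3 while the aryl-bearing alkyne carbon stays outside the ring. No stereocentre is created and the C4-H bond is untouched in this neutral to weakly acidic medium, so C4 stays R; delivery of C2 and Pd to the same alkyne face, then H in place of Pd, puts H on the carbonyl side and ring A on the C4 side, which is the E alkene. The selectivity needed is regiochemical (acyl to C3 and not to the aryl carbon, which would give a six-membered 6-endo lactone) and the three-atom O1-C5-C4 tether secures it, while CO pressure and phosphine-ligated, weakly electrophilic palladium should hold back direct 5-endo attack of the hydroxyl on the alkyne.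

Step 9
Reactants: 14 (R,E)-3-(3,4-dimethoxybenzylidene)-4-(3,4,5-trimethoxybenzyl)dihydrofuran-2(3H)-one
Product: 15 (3S,4R)-3-(3,4-dimethoxybenzyl)-4-(3,4,5-trimethoxybenzyl)dihydrofuran-2(3H)-one (cis lactone)
Conditions: H2 (1 atm), 10% Pd/C, EtOAc, rt
Reagents that add atoms: none
Why: Heterogeneous catalytic hydrogenation: syn delivery of H2 to the alkene face remote from the C4 ring B methylene should set C3 as S (cis lactone), and any trans isomer formed alongside is already 16 and is simply carried into step 10.

Step 10
Reactants: 15 (3S,4R)-3-(3,4-dimethoxybenzyl)-4-(3,4,5-trimethoxybenzyl)dihydrofuran-2(3H)-one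
Product: 16 (3R,4R)-3-(3,4-dimethoxybenzyl)-4-(3,4,5-trimethoxybenzyl)dihydrofuran-2(3H)-one (target)
Conditions: DBU (1 equiv), toluene, 80 °C
Reagents that add atoms: none
Why: Base-mediated epimerisation under thermodynamic control: reversible deprotonation of C3-H (the only acidic C-H, alpha to C2) and reprotonation should funnel the crowded cis lactone into the trans (3R,4R) isomer with the two benzyl arms on opposite faces, while the non-acidic C4 is untouched.

Compound list
1 | diethyl malonate | CCOC(=O)CC(=O)OCC | starting material
2 | 3,4,5-trimethoxybenzyl chloride | COc1cc(CCl)cc(OC)c1OC | starting material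
3 | sodium diethyl malonate (sodium enolate of 1) | CCOC(=O)[CH-]C(=O)OCC.[Na+] | intermediate
4 | diethyl 2-(3,4,5-trimethoxybenzyl)malonate | CCOC(=O)C(Cc1cc(OC)c(OC)c(OC)c1)C(=O)OCC | intermediate
5 | 2-(3,4,5-trimethoxybenzyl)propane-1,3-diol | OCC(CO)Cc1cc(OC)c(OC)c(OC)c1 | intermediate
6 | (R)-3-hydroxy-2-(3,4,5-trimethoxybenzyl)propyl acetate | CC(=O)OC[C@@H](CO)Cc1cc(OC)c(OC)c(OC)c1 | intermediate
7 | (S)-2-formyl-3-(3,4,5-trimethoxyphenyl)propyl acetate | CC(=O)OC[C@@H](C=O)Cc1cc(OC)c(OC)c(OC)c1 | intermediate
8 | (R)-4,4-dibromo-2-(3,4,5-trimethoxybenzyl)but-3-en-1-yl acetate | CC(=O)OC[C@@H](C=C(Br)Br)Cc1cc(OC)c(OC)c(OC)c1 | intermediate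
9 | dilithiated alkynol (O,C-dilithium derivative of 10) | [Li]OC[C@@H](C#C[Li])Cc1cc(OC)c(OC)c(OC)c1 | intermediate
10 | (R)-2-(3,4,5-trimethoxybenzyl)but-3-yn-1-ol | OC[C@@H](C#C)Cc1cc(OC)c(OC)c(OC)c1 | intermediate
11 | 4-iodo-1,2-dimethoxybenzene | COc1ccc(I)cc1OC | starting material
12 | (R)-4-(3,4-dimethoxyphenyl)-2-(3,4,5-trimethoxybenzyl)but-3-yn-1-ol | OC[C@@H](C#Cc1ccc(OC)c(OC)c1)Cc1cc(OC)c(OC)c(OC)c1 | intermediate
13 | carbon monoxide | [C-]#[O+] | starting material
14 | (R,E)-3-(3,4-dimethoxybenzylidene)-4-(3,4,5-trimethoxybenzyl)dihydrofuran-2(3H)-one | COc1ccc(/C=C2/C(=O)OC[C@@H]2Cc2cc(OC)c(OC)c(OC)c2)cc1OC | intermediate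
15 | (3S,4R)-3-(3,4-dimethoxybenzyl)-4-(3,4,5-trimethoxybenzyl)dihydrofuran-2(3H)-one | COc1ccc(C[C@@H]2C(=O)OC[C@@H]2Cc2cc(OC)c(OC)c(OC)c2)cc1OC | intermediate
16 | (3R,4R)-3-(3,4-dimethoxybenzyl)-4-(3,4,5-trimethoxybenzyl)dihydrofuran-2(3H)-one | COc1ccc(C[C@H]2C(=O)OC[C@@H]2Cc2cc(OC)c(OC)c(OC)c2)cc1OC | target

Total step count: 10. Longest linear sequence: 10 steps (1 or 2 to 16). Compounds 11 and 13 are bought and enter directly.

Steps most likely to fail

**Step 8.** Insertion of the hindered, electron-rich internal alkyne into the Pd-acyl bond may be slow. That would leave time for 5-endo cycloisomerisation of the alkynol or for decay of the catalyst to palladium metal. The fallback sets out from 10 and comes back at 15. It carbonylates first and attaches ring A afterwards. The terminal alkynol 10, the best-behaved substrate class for PdCl2(PPh3)2/SnCl2/CO in MeCN, should give (R)-3-methylene-4-(3,4,5-trimethoxybenzyl)dihydrofuran-2(3H)-one F1. Rhodium-catalysed conjugate addition of 3,4-dimethoxyphenylboronic acid ([Rh(cod)Cl]2, KOH, dioxane/H2O, 50 °C) then bonds ring A to the exocyclic methylene carbon. Protonation of the rhodium enolate at C3 gives 15 mixed with 16, which enters step 10. Steps 7 to 9 are bypassed.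

**Step 5.** Aldehyde 7 may lose acetic acid by beta-elimination or enolise before or during the olefination, eroding both material and the configuration at C4. The fallback sets out from 5 and comes back at 10. It exchanges the roles of the two arms, so that the aldehyde carries a silyl ether, a much poorer leaving group.
- Ac2O/pyridine converts 5 into 2-(3,4,5-trimethoxybenzyl)propane-1,3-diyl diacetate F2.
- The same lipase in pH 7 phosphate buffer hydrolyses the pro-R ester to (S)-3-hydroxy-2-(3,4,5-trimethoxybenzyl)propyl acetate F3.
- TBSCl/imidazole gives (R)-3-((tert-butyldimethylsilyl)oxy)-2-(3,4,5-trimethoxybenzyl)propyl acetate F4.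
- K2CO3/MeOH frees (R)-3-((tert-butyldimethylsilyl)oxy)-2-(3,4,5-trimethoxybenzyl)propan-1-ol F5.
- TEMPO/PhI(OAc)2 gives (S)-3-((tert-butyldimethylsilyl)oxy)-2-(3,4,5-trimethoxybenzyl)propanal F6.
- The Ohira-Bestmann reagent (dimethyl (1-diazo-2-oxopropyl)phosphonate, K2CO3, MeOH) gives (R)-tert-butyldimethyl((2-(3,4,5-trimethoxybenzyl)but-3-yn-1-yl)oxy)silane F7.
- TBAF in THF returns 10.

This path is longer, but each operation is standard for beta-silyloxy alpha-branched aldehydes.

**Step 9.** Palladium may move the exocyclic double bond into the ring (C3=C4) ahead of hydrogen uptake, which would erase the C4 stereocentre. The fallback sets out from 14 and comes back at 15. It replaces surface hydrogenation by copper hydride conjugate reduction (Cu(OAc)2·H2O cat., 1,2-bis(diphenylphosphino)benzene, polymethylhydrosiloxane, t-BuOH, toluene, rt). Hydride goes only to the benzylic beta-carbon and t-BuOH protonates the copper enolate at C3. The C4-H bond is never engaged, and the resulting mixture of 15 and 16 goes into step 10.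

Further compounds
F1 | step 8 | (R)-3-methylene-4-(3,4,5-trimethoxybenzyl)dihydrofuran-2(3H)-one | C=C1C(=O)OC[C@@H]1Cc1cc(OC)c(OC)c(OC)c1
F2 | step 5 | 2-(3,4,5-trimethoxybenzyl)propane-1,3-diyl diacetate | CC(=O)OCC(COC(C)=O)Cc1cc(OC)c(OC)c(OC)c1
F3 | step 5 | (S)-3-hydroxy-2-(3,4,5-trimethoxybenzyl)propyl acetate | CC(=O)OC[C@H](CO)Cc1cc(OC)c(OC)c(OC)c1
F4 | step 5 | (R)-3-((tert-butyldimethylsilyl)oxy)-2-(3,4,5-trimethoxybenzyl)propyl acetate | CC(=O)OC[C@H](CO[Si](C)(C)C(C)(C)C)Cc1cc(OC)c(OC)c(OC)c1
F5 | step 5 | (R)-3-((tert-butyldimethylsilyl)oxy)-2-(3,4,5-trimethoxybenzyl)propan-1-ol | OC[C@H](CO[Si](C)(C)C(C)(C)C)Cc1cc(OC)c(OC)c(OC)c1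
F6 | step 5 | (S)-3-((tert-butyldimethylsilyl)oxy)-2-(3,4,5-trimethoxybenzyl)propanal | O=C[C@H](CO[Si](C)(C)C(C)(C)C)Cc1cc(OC)c(OC)c(OC)c1
F7 | step 5 | (R)-tert-butyldimethyl((2-(3,4,5-trimethoxybenzyl)but-3-yn-1-yl)oxy)silane | C#C[C@H](CO[Si](C)(C)C(C)(C)C)Cc1cc(OC)c(OC)c(OC)c1
F0 | step 9 | none | none
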